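Readings and results come from a simulation with made-up constants.

For late times in this flask we reckon what the incoming ligand can pay for, not how fast it pays.

in all of them: starting complex 10 mM

|  | incoming ligand | remark | time |
|---|---|---|---|
| dusk | 4.8 mM | run made earlier |  |
| flask | 9.50 mM |  | 4.0 d |
dusk run (percent of the starting complex charged)

| time / h | starting complex / % | complex with two exchanged / % |
|---|---|---|
| 0.833 | 97.5 | 0.2 |
| 2.00 | 96.9 | 0.4 |
| 4.00 | 92.8 | 0.5 |
| 10.0 | 87.1 | 0 |

(each reading ± 0.5 percentage points)
- the analysis behind the earlier runs scatters by 0.5 percentage points, standard deviation
- the earlier runs do not show how much of incoming ligand is bound; that part of a forecast is a guess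
- no earlier run changes the charge of incoming ligand; that part of a forecast is a guess
- part of the starting complex that has reacted at 4.0 d
- share of the unused incoming ligand that is free and not bound as idle adduct, at 4.0 d

The last dusk reading shows 12.9% of the starting complex reacted after 10.0 h. Held at that dusk pace, 4.0 d covers 124% of the charge, more than the whole of it, so we look to the supply of ligand.

Turn the question round: for the starting complex to run out first, the ligand budget, incoming ligand charged per starting complex charged, 0.950, has to reach the ligand taken up per complex reacted. That cost is one at the least, and the flask's budget stands below one, so in this flask incoming ligand is the limiting reagent. We go round twice, taking the reacted fraction as budget over cost, with the whole budget taken up: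

first round, cost 1: reacted fraction at most 95.0%

second round, cost 2: reacted fraction near 47.5%

The second round puts the first answer back: we guess that each exchange sets a partner free and that this partner, as idle adduct, holds one more incoming ligand. The earlier runs do not show this, but we commit to it, with a free share below 50.0%.

The forecast gave 71% reacted and 85% free, saying "Most unused ligand is then probably free". Its reacted share stands above ours and, with the whole budget taken up, means a cost of 1.34.

The flask gives 49.8% reacted and 7.66% free.

    starting complex + incoming ligand ⇌ leaving ligand + complex with one exchanged (K = 100, k = 0.0710 L mol⁻¹ min⁻¹)
    complex with one exchanged + incoming ligand ⇌ leaving ligand + complex with two exchanged (K = 9.50, k = 0.00730 L mol⁻¹ min⁻¹)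
    complex with two exchanged + incoming ligand ⇌ leaving ligand + complex with three exchanged (K = 1.40, k = 0.0370 L mol⁻¹ min⁻¹)
    complex with three exchanged + incoming ligand ⇌ leaving ligand + complex with four exchanged (K = 0.110, k = 0.160 L mol⁻¹ min⁻¹)
    leaving ligand + incoming ligand ⇌ idle adduct, settled at all times (K = 9800 L mol⁻¹)
    complex with two exchanged + incoming ligand → over-reaction product (k = 0.0330 L mol⁻¹ min⁻¹)

At 4.00 d the flask holds 3.96 mM of idle adduct, and 3.5% of its incoming ligand stands unbound, so the part of its budget taken up comes to a cost of 1.84 per complex reacted. The neighbour charged with 40 mM of starting complex has a budget of 0.237. At 4.00 d it keeps 0.76% of its incoming ligand unbound and has 16.5% reacted, a cost of 1.43.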